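**Strategy.** The quinone ring is cut at C1–C8a and at C2=C3 (numbering of 2-methyl-3-octaprenyl-1,4-naphthoquinone). Both bonds form in one pot from an o-iodoaryl ketone and propyne. Sonogashira coupling joins C8a to the alkyne terminus (future C1); the enolate of the C4 ketone then closes its chain-bearing α-carbon (C3) onto the methyl-bearing alkyne carbon (C2), 6-endo-dig, to a 1-naphthol. The step exploits the C4 carbonyl, which acidifies C3–H and sits ortho to C8a, and the C2-methyl/C1 pair as a propyne unit. C1 is oxygenated afterwards to the quinone. The all-E C40 chain comes from two geranylgeraniol units by sulfone coupling.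

Key step: step 10

Remark: the target has no stereocentre, so the stereochemical task is read as the seven E trisubstituted alkenes. Six are taken over from commercial (2E,6E,10E)-geranylgeraniol and one is set in step 4. 2'-Iodoacetophenone and propyne are also taken as commercial.

**Step 1**
Reactants: 1 (2E,6E,10E)-geranylgeraniol
Product: 2 (2E,6E,10E)-geranylgeranyl bromide
Conditions: PBr3 (0.4 equiv), Et2O, −10 °C, dark; used crude
Reagents that add atoms: phosphorus tribromide, BrP(Br)Br
Why: Bromination of a primary allylic alcohol with PBr3 runs by SN2 displacement of the phosphite ester at low temperature, so the 2E double bond should neither migrate nor isomerise.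

**Step 2**
Reactants: 2 (2E,6E,10E)-geranylgeranyl bromide
Product: 3 (2E,6E,10E)-geranylgeranyl phenyl sulfone
Conditions: PhSO2Na, DMF, rt
Reagents that add atoms: sodium benzenesulfinate, [Na+].[O-]S(=O)c1ccccc1
Why: S-alkylation of the sulfinate by the primary allylic bromide (SN2) should give the allyl sulfone whose α-carbanion is the nucleophile of the sulfone coupling in step 6.

**Step 3**
Reactants: 1 (2E,6E,10E)-geranylgeraniol
Product: 4 (2E,6E,10E)-geranylgeranyl acetate
Conditions: Ac2O, pyridine, DMAP (cat.), CH2Cl2, rt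
Reagents that add atoms: acetic anhydride, CC(=O)OC(C)=O
Why: DMAP-catalysed acylation protects the allylic hydroxyl against the oxidant of step 4 and the carbanion of step 6.

**Step 4**
Reactants: 4 (2E,6E,10E)-geranylgeranyl acetate
Product: 5 (2E,6E,10E,14E)-16-hydroxy-3,7,11,15-tetramethylhexadeca-2,6,10,14-tetraen-1-yl acetate
Conditions: SeO2 (cat.), salicylic acid (cat.), t-BuOOH (70% aq.), CH2Cl2, rt
Reagents that add atoms: tert-butyl hydroperoxide, CC(C)(C)OO; selenium dioxide (catalytic oxygen carrier), O=[Se]=O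
Why: Sharpless SeO2/t-BuOOH allylic oxidation (ene reaction, then [2,3]-sigmatropic shift) should attack the E-methyl group of the terminal, least hindered trisubstituted alkene, which sets the 14E geometry.

**Step 5**
Reactants: 5 (2E,6E,10E,14E)-16-hydroxygeranylgeranyl acetate
Product: 6 (2E,6E,10E,14E)-16-bromo-3,7,11,15-tetramethylhexadeca-2,6,10,14-tetraen-1-yl acetate
Conditions: CBr4, PPh3, CH2Cl2, −20 → 0 °C
Reagents that add atoms: carbon tetrabromide, BrC(Br)(Br)Br
Why: The Appel reaction should convert the primary allylic alcohol to the bromide by SN2 on the alkoxyphosphonium ion, without allylic transposition and with the acetate untouched.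

**Step 6**
Reactants: 3 (2E,6E,10E)-geranylgeranyl phenyl sulfone; 6 (2E,6E,10E,14E)-16-bromogeranylgeranyl acetate
Product: 7 (2E,6E,10E,14E,18E,22E,26E)-3,7,11,15,19,23,27,31-octamethyl-17-(phenylsulfonyl)dotriaconta-2,6,10,14,18,22,26,30-octaen-1-yl acetate (racemic at C17)
Conditions: 3, n-BuLi, THF, −78 °C; then 6, −78 → −30 °C
Reagents that add atoms: none
Why: α-Alkylation of the lithiated allyl sulfone by the primary allylic bromide (Biellmann-type sulfone coupling, SN2) should join the two C20 units head to tail without touching a double bond; the new sulfone-bearing centre is racemic and is removed in step 7.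

**Step 7**
Reactants: 7 C40 sulfone acetate
Product: 8 (2E,6E,10E,14E,18E,22E,26E)-octaprenol (3,7,11,15,19,23,27,31-octamethyldotriaconta-2,6,10,14,18,22,26,30-octaen-1-ol)
Conditions: LiEt3BH (excess), THF, 0 °C; then PdCl2(dppp) (5 mol%), 0 °C → rt
Reagents that add atoms: none
Why: Excess LiEt3BH should first reduce the acetate to the alkoxide, and Pd-catalysed reductive desulfonylation through the π-allyl complex should then deliver hydride to the less substituted terminus, which keeps the 18E alkene in place and removes the sulfone centre.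

**Step 8**
Reactants: 8 (all-E)-octaprenol
Product: 9 (2E,6E,10E,14E,18E,22E,26E)-octaprenyl bromide
Conditions: PBr3 (0.4 equiv), Et2O, −10 °C, dark; used crude
Reagents that add atoms: phosphorus tribromide, BrP(Br)Br
Why: As in step 1, SN2 bromination of the primary allylic alcohol should keep the 2E geometry.

**Step 9**
Reactants: 10 2'-iodoacetophenone [1-(2-iodophenyl)ethan-1-one]; 9 (all-E)-octaprenyl bromide
Product: 11 (4E,8E,12E,16E,20E,24E,28E)-1-(2-iodophenyl)-5,9,13,17,21,25,29,33-octamethyltetratriaconta-4,8,12,16,20,24,28,32-octaen-1-one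
Conditions: 10 (2 equiv), LiHMDS (2 equiv), THF, −78 °C; DMPU, then 9 (1 equiv), −78 → 0 °C
Reagents that add atoms: none
Why: SN2 alkylation of the lithium enolate of the methyl ketone by the primary allylic bromide should place the chain on the α-carbon with the E geometry kept, and the excess of enolate limits double alkylation.

**Step 10**
Reactants: 11 o-iodoaryl ketone; 12 propyne
Product: 14 3-methyl-2-[(2E,6E,10E,14E,18E,22E,26E)-3,7,11,15,19,23,27,31-octamethyldotriaconta-2,6,10,14,18,22,26,30-octaen-1-yl]naphthalen-1-ol, via alkynyl ketone 13 (not isolated)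
Conditions: PdCl2(PPh3)2 (3 mol%), CuI (5 mol%), Et3N, THF, propyne (3 equiv), rt; excess propyne purged with N2; then KHMDS (3 equiv), toluene, −78 °C → rt; aq. NH4Cl
Reagents that add atoms: none
Why: Pd(0)/Cu(I) Sonogashira coupling first joins the iodide-bearing ring carbon (future C8a) to the terminal carbon of propyne (future C1) to give 13; KHMDS then forms the potassium enolate of the aryl ketone, whose chain-bearing α-carbon (future C3) adds to the methyl-bearing alkyne carbon (future C2), and proton shift gives the aromatic naphtholate. The closest known reaction type is Sonogashira coupling of an o-haloaryl ketone followed by base-mediated benzannulation of the o-alkynylaryl ketone to a 1-naphthol, here run in one pot. The new six-membered ring closes by carbanionic 6-endo-dig C–C attack (the same ring results if the propynyl group first isomerises to the allene and closes by 6π-electrocyclisation). No stereocentre is formed, and the seven E double bonds of the chain should not be touched by amine, Pd/Cu or amide base at or below room temperature. The step needs C- over O-cyclisation and 6-endo over 5-exo closure, which the potassium enolate in toluene/THF and the irreversible aromatisation of the 6-endo adduct should secure; the methyl group ends on C2 because only the terminal carbon of propyne can couple to the aryl iodide.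

**Step 11**
Reactants: 14 3-methyl-2-octaprenylnaphthalen-1-ol
Product: 15 menaquinone-8
Conditions: O2 (1 atm), Co(salen) (10 mol%), THF/DMF, rt
Reagents that add atoms: dioxygen, O=O
Why: Cobalt–salen-catalysed aerobic oxidation of a phenol with a free para position (phenoxyl radical trapped by the cobalt–dioxygen species at C4 of the naphthol) should give the 1,4-quinone and leave the isolated trisubstituted alkenes alone.

**Compound list**

1 | (2E,6E,10E)-geranylgeraniol | CC(C)=CCC/C(C)=C/CC/C(C)=C/CC/C(C)=C/CO | starting material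
2 | (2E,6E,10E)-geranylgeranyl bromide | CC(C)=CCC/C(C)=C/CC/C(C)=C/CC/C(C)=C/CBr | intermediate
3 | (2E,6E,10E)-geranylgeranyl phenyl sulfone | CC(C)=CCC/C(C)=C/CC/C(C)=C/CC/C(C)=C/CS(=O)(=O)c1ccccc1 | intermediate
4 | (2E,6E,10E)-geranylgeranyl acetate | CC(C)=CCC/C(C)=C/CC/C(C)=C/CC/C(C)=C/COC(C)=O | intermediate
5 | (2E,6E,10E,14E)-16-hydroxy-3,7,11,15-tetramethylhexadeca-2,6,10,14-tetraen-1-yl acetate | OC/C(C)=C/CC/C(C)=C/CC/C(C)=C/CC/C(C)=C/COC(C)=O | intermediate
6 | (2E,6E,10E,14E)-16-bromo-3,7,11,15-tetramethylhexadeca-2,6,10,14-tetraen-1-yl acetate | BrC/C(C)=C/CC/C(C)=C/CC/C(C)=C/CC/C(C)=C/COC(C)=O | intermediate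
7 | (2E,6E,10E,14E,18E,22E,26E)-3,7,11,15,19,23,27,31-octamethyl-17-(phenylsulfonyl)dotriaconta-2,6,10,14,18,22,26,30-octaen-1-yl acetate, racemic at C17 | CC(C)=CCC/C(C)=C/CC/C(C)=C/CC/C(C)=C/C(S(=O)(=O)c1ccccc1)C/C(C)=C/CC/C(C)=C/CC/C(C)=C/CC/C(C)=C/COC(C)=O | intermediate
8 | (2E,6E,10E,14E,18E,22E,26E)-octaprenol | CC(C)=CCC/C(C)=C/CC/C(C)=C/CC/C(C)=C/CC/C(C)=C/CC/C(C)=C/CC/C(C)=C/CC/C(C)=C/CO | intermediate
9 | (2E,6E,10E,14E,18E,22E,26E)-octaprenyl bromide | CC(C)=CCC/C(C)=C/CC/C(C)=C/CC/C(C)=C/CC/C(C)=C/CC/C(C)=C/CC/C(C)=C/CC/C(C)=C/CBr | intermediate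
10 | 2'-iodoacetophenone | CC(=O)c1ccccc1I | starting material
11 | (4E,8E,12E,16E,20E,24E,28E)-1-(2-iodophenyl)-5,9,13,17,21,25,29,33-octamethyltetratriaconta-4,8,12,16,20,24,28,32-octaen-1-one | CC(C)=CCC/C(C)=C/CC/C(C)=C/CC/C(C)=C/CC/C(C)=C/CC/C(C)=C/CC/C(C)=C/CC/C(C)=C/CCC(=O)c1ccccc1I | intermediate
12 | propyne | CC#C | starting material
13 | (4E,8E,12E,16E,20E,24E,28E)-5,9,13,17,21,25,29,33-octamethyl-1-[2-(prop-1-yn-1-yl)phenyl]tetratriaconta-4,8,12,16,20,24,28,32-octaen-1-one | CC(C)=CCC/C(C)=C/CC/C(C)=C/CC/C(C)=C/CC/C(C)=C/CC/C(C)=C/CC/C(C)=C/CC/C(C)=C/CCC(=O)c1ccccc1C#CC | intermediate (not isolated)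
14 | 3-methyl-2-[(all-E)-octaprenyl]naphthalen-1-ol | CC(C)=CCC/C(C)=C/CC/C(C)=C/CC/C(C)=C/CC/C(C)=C/CC/C(C)=C/CC/C(C)=C/CC/C(C)=C/Cc1c(C)cc2ccccc2c1O | intermediate
15 | menaquinone-8, 2-methyl-3-[(all-E)-octaprenyl]naphthalene-1,4-dione | CC(C)=CCC/C(C)=C/CC/C(C)=C/CC/C(C)=C/CC/C(C)=C/CC/C(C)=C/CC/C(C)=C/CC/C(C)=C/CC1=C(C)C(=O)c2ccccc2C1=O | target

**Step count.** Total: 11 steps. Longest linear sequence: 9 steps (steps 3, 4, 5, 6, 7, 8, 9, 10, 11 from geranylgeraniol).

**Steps most likely to fail**

Step 10. After the coupling the enolate may close through oxygen or in the 5-exo mode, or the salts and metal residues of the first stage may divert the base stage. The fallback sets out from 11 and comes back at 14. 11 and 12 are coupled under the Sonogashira conditions alone and 13 is isolated. TBSOTf, Et3N, CH2Cl2, 0 °C should give the tert-butyldimethylsilyl (Z)-enol ether F1. PtCl2 (5 mol%), toluene, 80 °C should close it by π-acid-catalysed 6-endo-dig attack of the enol ether on the alkyne to the naphthyl silyl ether F2. TBAF, THF, 0 °C then gives 14.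

Step 9. Proton exchange between the product ketone and unreacted enolate may lead to double alkylation, and O-alkylation may compete. The fallback sets out from 9 and comes back at 11. Commercial ethyl 3-(2-iodophenyl)-3-oxopropanoate (CCOC(=O)CC(=O)c1ccccc1I) with K2CO3 in acetone at rt is C-alkylated by 9 to the β-keto ester F3. LiOH, THF/H2O, rt, then citric acid and gentle warming (40 °C) should hydrolyse and decarboxylate it to 11.

Step 4. The oxidation may fail to discriminate between the terminal and the three internal trisubstituted alkenes and may run on to the enal. The fallback sets out from 4 and comes back at 5. NBS, THF/H2O, 0 °C (terminal-selective bromohydrin formation) should give the bromohydrin F4. DBU, CH2Cl2, rt closes it to the terminal epoxide F5. HIO4·2H2O, THF/Et2O, 0 °C cleaves this to the trisnor aldehyde F6. E-selective Wittig reaction with 2-(triphenylphosphoranylidene)propanal in toluene at 80 °C gives the enal F7. Luche reduction (NaBH4, CeCl3·7H2O, MeOH, −20 °C) then gives 5.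

**Further compounds**

F1 | step 10 | tert-butyldimethylsilyl (Z)-enol ether of 13 | CC(C)=CCC/C(C)=C/CC/C(C)=C/CC/C(C)=C/CC/C(C)=C/CC/C(C)=C/CC/C(C)=C/CC/C(C)=C/C/C=C(\O[Si](C)(C)C(C)(C)C)c1ccccc1C#CC
F2 | step 10 | tert-butyldimethyl{[3-methyl-2-((all-E)-octaprenyl)naphthalen-1-yl]oxy}silane | CC(C)=CCC/C(C)=C/CC/C(C)=C/CC/C(C)=C/CC/C(C)=C/CC/C(C)=C/CC/C(C)=C/CC/C(C)=C/Cc1c(C)cc2ccccc2c1O[Si](C)(C)C(C)(C)C
F3 | step 9 | ethyl (4E,8E,12E,16E,20E,24E,28E)-2-(2-iodobenzoyl)-5,9,13,17,21,25,29,33-octamethyltetratriaconta-4,8,12,16,20,24,28,32-octaenoate (racemic) | CC(C)=CCC/C(C)=C/CC/C(C)=C/CC/C(C)=C/CC/C(C)=C/CC/C(C)=C/CC/C(C)=C/CC/C(C)=C/CC(C(=O)OCC)C(=O)c1ccccc1I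
F4 | step 4 | (2E,6E,10E)-14-bromo-15-hydroxy-3,7,11,15-tetramethylhexadeca-2,6,10-trien-1-yl acetate (racemic) | CC(C)(O)C(Br)CC/C(C)=C/CC/C(C)=C/CC/C(C)=C/COC(C)=O
F5 | step 4 | (2E,6E,10E)-13-(3,3-dimethyloxiran-2-yl)-3,7,11-trimethyltrideca-2,6,10-trien-1-yl acetate (racemic) | CC1(C)OC1CC/C(C)=C/CC/C(C)=C/CC/C(C)=C/COC(C)=O
F6 | step 4 | (2E,6E,10E)-3,7,11-trimethyl-14-oxotetradeca-2,6,10-trien-1-yl acetate | O=CCC/C(C)=C/CC/C(C)=C/CC/C(C)=C/COC(C)=O
F7 | step 4 | (2E,6E,10E,14E)-3,7,11,15-tetramethyl-16-oxohexadeca-2,6,10,14-tetraen-1-yl acetate | O=C/C(C)=C/CC/C(C)=C/CC/C(C)=C/CC/C(C)=C/COC(C)=O
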